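The data are calculated with constants of no real substance, noise included.

Give every molecule of target an age, and ask how many survive it.

| setting | east | west | south-east | south | Tuesday's | Wednesday's | Thursday's |
|---|---|---|---|---|---|---|---|
| substrate | 0.050 M | 0.025 M | 0.10 M | 0.050 M | 0.050 M | 0.050 M | 0.050 M (fed, over 0.750 h) |
| catalyst | 2.5 mM | 2.5 mM | 2.5 mM | 1.2 mM | 2.5 mM | 2.5 mM | 2.5 mM |
| remark | run made earlier | run made earlier | run made earlier | run made earlier | a single well-mixed tank run continuously and read at steady state, 1.5 h in it on average | a closed flask charged with all of it at once and left for 1.5 h | a stirred flask in which substrate is dosed at a steady rate over 0.750 h without added volume, worked up at 1.5 h |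
| time |  |  |  |  |  | 1.5 h | 1.5 h |

| run | time / min | target / % |
|---|---|---|
| east | 4.00 | 35 |
| east | 10.0 | 59 |
| east | 25.0 | 69 |
| east | 50.0 | 54 |
| west | 6.00 | 40 |
| west | 20.0 | 70 |
| west | 40.0 | 62 |
| west | 50.0 | 56 |
| south-east | 15.0 | 67 |
| south-east | 25.0 | 71 |
| south-east | 40.0 | 65 |
| south-east | 50.0 | 54 |
| south | 4.00 | 16 |
| south | 10.0 | 37 |
| south | 25.0 | 56 |
| south | 50.0 | 51 |

(readings scatter by 2 percentage points)

* the set-up with the highest amount of target at the outlet or at the end, in percent of the substrate put in ("none" if the first two lie within 2 percentage points) (Tuesday's / Wednesday's / Thursday's / none)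
* amount of target at the outlet or at the end, in percent of the substrate put in, Tuesday's
* amount of target at the outlet or at the end, in percent of the substrate put in, Wednesday's
* amount of target at the outlet or at the end, in percent of the substrate put in, Thursday's

- the stated concentrations are those of everything mixed, before any reaction; amounts are the same in each set-up
- the feed brings no volume worth counting
- the earlier runs were made in a closed, stirred flask

At 2.5 mM of catalyst the east, west and south-east runs, though at different [substrate], read close together, as a pseudo-first-order step does. The east run's first reading, 35 % after 4.00 min, then reads, with the loss of target in those first minutes set aside, as a mean wait of 9.29 min before substrate becomes target. The east, west and south-east runs read 54 %, 56 % and 54 % at 50.0 min, so target aged 40.7 min is down to their mean. That reads as a survival time of target, the mean time a molecule of it lasts, of 67.4 min, in this rule: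

target left = exp(−age / survival time)

Wednesday's target has on average the age 90 min minus the wait, which by the rule gives 30.2 %. That is my lower bound for Thursday's, as if every dose were as old as the first. The last dose, 45 min later, gives the upper bound, 58.9 %.

By the rule, Thursday's is the mean of the survival curve over the doses; that curve bends upward, so its mean lies above its value at the mean age and below the midpoint of the two ends:

42.2 % < Thursday's < 44.5 %

The mean itself is 43.0 %, so using the mean age costs 0.80 percentage points. Averaging over the tank's spread of ages gives me 38.8 % for Tuesday's.

The forecast says Thursday's, with 37 % for Tuesday's, 28 % for Wednesday's and 41 % for Thursday's, the last by “Averaging the batch curve over that window”. Its Thursday's number lies 1.2 points under my lower edge, and a reading scatters by 2 points.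

Tuesday's gives 39.2 %, Wednesday's 31.9 % and Thursday's 44.1 %, so Thursday's is best, and Thursday's number lies inside my bracket.

    substrate ⇌ other conformer (K = 1.40, k = 6.20 × 10⁻⁵ /s)
    substrate + catalyst → catalyst + target (k = 0.710 /M/s)
    catalyst + other conformer → catalyst + isomer of the product (k = 0.540 /M/s)
    target → over-reaction product (k = 2.30 × 10⁻⁴ /s)

Thursday's held 60.2 % target and 20.0 % substrate at 0.750 h. The rule carries these forward to 42.7 %.

For a flask with 0.0010 M of catalyst and Wednesday's other settings, I stretch the wait in proportion to the lower [catalyst], to 23.2 min. The same survival time then gives 37.1 %; that flask gives 36.1 %.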